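Count the chains from the charge before trusting any reading of the monomer.

| setting | south-west | east | flask |
|---|---|---|---|
| free monomer | 0.17 M | 0.38 M | 0.25 M |
| transfer agent | 2.5 mM | 2.5 mM | 2.50 mM |
| initiator | 10 mol% | 10 mol% | 10 mol% |
| remark | run made earlier | run made earlier |  |
| time |  |  | 3.0 h |

| run | time / h | monomer in chains / % | free monomer / % |
|---|---|---|---|
| south-west | 0.250 | 6.2 | 88.6 |
| south-west | 0.833 | 15.6 | 70.0 |
| south-west | 1.33 | 20.7 | 58.6 |
| south-west | 2.00 | 25.6 | 45.8 |
| south-west | 3.00 | 30.7 | 31.5 |
| east | 0.250 | 11.4 | 83.2 |
| east | 0.417 | 17.3 | 75.0 |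
| east | 0.833 | 27.7 | 58.4 |
| east | 1.50 | 39.0 | 39.8 |
| east | 3.00 | 53.7 | 17.5 |

(readings scatter by 0.3 percentage points)

* average number of monomer units in a chain (chains begun, living or dead) at 3.0 h
* part of the free monomer that has reacted at 3.0 h

- the average divides the monomer in chains by the number of chains begun, living and dead together
- the earlier runs do not show the number of chains; that part of a forecast is a guess

I kept a ledger of the free monomer at 3.0 h. In the south-west run, 31.5 % stayed free and 30.7 % stood in chains, so 37.8 % had gone elsewhere. In the east run, 17.5 % stayed free and 53.7 % stood in chains, so 28.8 % had gone elsewhere.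

I joined these two ends in a straight line by charge. For the new flask I entered 39.5 % in chains and 26.2 % free, which left 34.3 % elsewhere. My c was therefore 73.8 %.

The earlier runs showed no chain count, so I guessed one chain per initiator, making initiator the limiting reagent for chains. The loading of 10 mol% applied to the free monomer, so the new flask's chain budget, the initiator charged, was 25.0 mM. That was ten times the transfer agent. The ledger put 0.0987 M of monomer in chains, and dividing by the budget gave me 3.95 units per chain.

The forecast said 38 and 75 %, on the words “I take the initiator as 10 mol% of the agent”.

The flask gave 4.13 units per chain and 74.6 % reacted.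

    free monomer + initiator → living end + monomer in chains (k = 18.0 L mol⁻¹ h⁻¹)
    free monomer + living end → monomer in chains + living end, rate k2*[living end]*[free monomer] (k = 10.0 L mol⁻¹ h⁻¹)
    living end + transfer agent → dead chain (kL = 120 L mol⁻¹ h⁻¹)
    free monomer → uncatalysed product (k = 0.210 h⁻¹)

At 3.00 h the flask held 0.079 % of its initiator, so nearly all of the chain budget of 25.0 mM had been used. The neighbour flask charged with 40 mol% of initiator kept 4.7 % of it and held 83.7 % of its charged free monomer in chains. Its budget of 100 mM, less that remainder, gives 2.20 units per chain, and that neighbour flask gave 2.20.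

The runs come from a simulation with made-up constants.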